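**Retrosynthetic overview**

1. Numbering (azulene): C1–C2 are the cyclopentane CH2 groups, C3 is C(OH)(i-Pr), C3a/C8a are the ring fusion (C8a bears CH3), C4–C8 are the seven-membered ring; β is the face of the C8a methyl.
2. Target ⇐ enedione 18 (C4 and C7 ketones, C5=C6): the 4α-OH comes from reduction directed by the 3β-OH, then vanilloylation; the 7β-OH comes from hydride addition anti to the C8a methyl.
3. 18 ⇐ oxa-bridged tricyclic enone 14: cuprate addition (C6 methyl), SmI2 cleavage of the C3a–O bond (gives C3a–H and C7–OH), then oxidation/dehydrogenation.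
4. 14 ⇐ 3-oxidopyrylium 13 by intramolecular [5+2] cycloaddition, which closes the cyclopentane (C3a–C8a) and the cycloheptene (C7–C8) together. 13 ⇐ furyl diol 10 (Achmatowicz) ⇐ furan + aldehyde 7 ⇐ Sharpless epoxide 4. Ring order: furan (bought), pyranone (step 6), then both carbocycles (step 8).
5. Enabling feature: C3a–C4(O)–C5=C6–C7(O) is a 3-oxidopyrylium in disguise (the five carbons of a dearomatised furyl carbinol, pyran oxygen on C7 and C3a). C3–C2–C1 is a three-atom tether from pyrylium C2 to the C8a(CH3)=C8H2 alkene, and the C3 tertiary alcohol next to the ylide steers the face.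

Key step: step 8

Remark on the chemistry: the tether forces the bridging oxygen onto the α face of C7 (cis to C1 at C8a), opposite to the target. C7 is therefore taken through the ketone and its β-hydroxyl is set by reduction in step 14.

Step 1
Reactants: 1 prop-2-yn-1-ol; 2 isopropylmagnesium chloride
Product: 3 3-methyl-2-methylidenebutan-1-ol
Conditions: i-PrMgCl (2.5 equiv), CuI (10 mol%), THF, −20 °C to rt; aq NH4Cl
Reagents that add atoms: none
Why: Copper-catalysed anti-carbomagnesiation of the propargylic alkoxide should place the isopropyl group on the internal alkyne carbon through a five-membered magnesium chelate, so that protonolysis gives the 1,1-disubstituted allylic alcohol with no stereocentre formed.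

Step 2
Reactants: 3 3-methyl-2-methylidenebutan-1-ol
Product: 4 [(2R)-2-(propan-2-yl)oxiran-2-yl]methanol
Conditions: Ti(OiPr)4 (10 mol%), D-(−)-diisopropyl tartrate (12 mol%), t-BuOOH (2 equiv), 4 Å MS, CH2Cl2, −20 °C
Reagents that add atoms: tert-butyl hydroperoxide CC(C)(C)OO
Why: Sharpless asymmetric epoxidation of a 2-substituted allylic alcohol, in which the titanium tartrate complex of the D-(−)-tartrate should deliver oxygen to the alkene face that gives the (R)-configured quaternary epoxide carbon, the future C3.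

Step 3
Reactants: 4 [(2R)-2-(propan-2-yl)oxiran-2-yl]methanol; 5 (2-methylprop-2-en-1-yl)magnesium chloride
Product: 6 (2R)-5-methyl-2-(propan-2-yl)hex-5-ene-1,2-diol
Conditions: 5 (3 equiv), CuI (10 mol%), THF, −40 to 0 °C; aq NH4Cl
Reagents that add atoms: none
Why: Copper-catalysed Grignard opening of the 2,2-disubstituted epoxide by SN2 attack at its unhindered CH2 terminus should install the 3-methylbut-3-enyl tether while the quaternary stereocentre is not involved and is carried over unchanged.

Step 4
Reactants: 6 (2R)-5-methyl-2-(propan-2-yl)hex-5-ene-1,2-diol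
Product: 7 (2R)-2-hydroxy-5-methyl-2-(propan-2-yl)hex-5-enal
Conditions: IBX (1.5 equiv), DMSO, rt
Reagents that add atoms: none
Why: IBX oxidation should convert the primary alcohol of the 1,2-diol into the aldehyde without glycol cleavage, and the tertiary alcohol and its stereocentre cannot react.

Step 5
Reactants: 7 (2R)-2-hydroxy-5-methyl-2-(propan-2-yl)hex-5-enal; 8 furan
Product: 10 (1RS,2R)-1-(furan-2-yl)-5-methyl-2-(propan-2-yl)hex-5-ene-1,2-diol, via 2-lithiofuran 9 (not isolated)
Conditions: furan (3.5 equiv), n-BuLi (3 equiv), THF, 0 °C; then 7, −78 °C; aq NH4Cl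
Reagents that add atoms: none
Why: 1,2-Addition of 2-lithiofuran (C2 lithiation of furan) to the aldehyde, after deprotonation of the tertiary hydroxyl by excess reagent, should give the furyl carbinol, whose new carbinol centre may form as a mixture because it becomes sp2 in step 8.

Step 6
Reactants: 10 (1RS,2R)-1-(furan-2-yl)-5-methyl-2-(propan-2-yl)hex-5-ene-1,2-diol
Product: 11 6-hydroxy-2-[(3R)-3-hydroxy-2,6-dimethylhept-6-en-3-yl]-2H-pyran-3(6H)-one
Conditions: NBS (1.05 equiv), NaHCO3, NaOAc, THF/H2O (4:1), 0 °C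
Reagents that add atoms: water O
Why: Achmatowicz rearrangement, in which NBS should oxidise the electron-rich furan much faster than the 1,1-disubstituted alkene and the secondary carbinol oxygen recloses to the 6-hydroxypyranone under buffered conditions, the two ring centres forming as mixtures that are erased in step 8.

Step 7
Reactants: 11 6-hydroxy-2-[(3R)-3-hydroxy-2,6-dimethylhept-6-en-3-yl]-2H-pyran-3(6H)-one
Product: 12 6-[(3R)-3-hydroxy-2,6-dimethylhept-6-en-3-yl]-5-oxo-5,6-dihydro-2H-pyran-2-yl acetate
Conditions: Ac2O (1.5 equiv), pyridine, DMAP (5 mol%), CH2Cl2, −10 to 0 °C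
Reagents that add atoms: acetic anhydride CC(=O)OC(C)=O
Why: Acetylation of the hemiacetal hydroxyl under mild base should provide the leaving group for ylide formation, the hindered tertiary alcohol being inert under these conditions.

Step 8
Reactants: 12 6-[(3R)-3-hydroxy-2,6-dimethylhept-6-en-3-yl]-5-oxo-5,6-dihydro-2H-pyran-2-yl acetate
Product: 14 3aα,7α-epoxy-3β-hydroxy-8aβ-methyl-3α-(propan-2-yl)-2,3,3a,7,8,8a-hexahydroazulen-4(1H)-one, via oxidopyrylium ylide 13 (not isolated)
Conditions: Et3N (3 equiv), MeCN (0.02 M), rt to 60 °C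
Reagents that add atoms: none
Why: Triethylamine should remove the acidic pyranone C2–H and expel acetate to give the 3-oxidopyrylium ylide 13, an aromatic carbonyl ylide whose C2 and C6 termini add suprafacially to the tethered C(CH3)=CH2 group in a concerted, thermally allowed six-electron intramolecular [5+2] cycloaddition. The closest known reaction type is the intramolecular 3-oxidopyrylium–alkene cycloaddition of 2-alkenyl-substituted acetoxypyranones with a three-atom tether. The cyclopentane closes by bonding of pyrylium C2 to the internal alkene carbon (5-exo with respect to the tether) and the cycloheptenone closes in the same event by bonding of the alkene CH2 to pyrylium C6, the pyran oxygen remaining as the 3aα,7α bridge of an 8-oxabicyclo[3.2.1]octenone. The three-atom tether can only span the bridgehead and the exo position of the two-carbon bridge, so the C8a methyl is forced endo (anti to the oxygen bridge), and C3a and C7 are necessarily bridged on one face. The face is chosen by the C3 carbinol centre: its hydroxyl should lie in the ylide plane, hydrogen-bonded to the oxido oxygen and free of allylic 1,3-strain, so the isopropyl group occupies one face and the tether folds over the other, which sets C3a, C7 and C8a relative to C3. The step needs this facial selectivity and cycloaddition in preference to ylide dimerisation, the latter being secured by the short tether and high dilution.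

Step 9
Reactants: 14 3aα,7α-epoxy-3β-hydroxy-8aβ-methyl-3α-(propan-2-yl)-2,3,3a,7,8,8a-hexahydroazulen-4(1H)-one
Product: 15 3aα,7α-epoxy-3β-hydroxy-6α,8aβ-dimethyl-3α-(propan-2-yl)-2,3,3a,5,6,7,8,8a-octahydroazulen-4(1H)-one
Conditions: Me2CuLi (3 equiv, from MeLi and CuI), Et2O, −78 to −40 °C; aq NH4Cl
Reagents that add atoms: methyllithium C[Li], delivered as lithium dimethylcuprate [Li+].C[Cu-]C
Why: Cuprate conjugate addition to the bicyclic enone from the exo face (syn to the oxygen bridge, away from the two-carbon bridge) should install the C6 methyl and remove the enone conjugation, so that only the C3a–O bond is activated in step 10, the C6 centre being temporary.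

Step 10
Reactants: 15 3aα,7α-epoxy-3β-hydroxy-6α,8aβ-dimethyl-3α-(propan-2-yl)-2,3,3a,5,6,7,8,8a-octahydroazulen-4(1H)-one
Product: 16 3β,7α-dihydroxy-6α,8aβ-dimethyl-3α-(propan-2-yl)-3aα-H-2,3,3a,5,6,7,8,8a-octahydroazulen-4(1H)-one
Conditions: SmI2 (2.5 equiv), THF/MeOH (10:1), −78 °C
Reagents that add atoms: none
Why: SmI2 reductive cleavage of the α-alkoxy ketone should break the C3a–O bond through the ketyl and leave the oxygen on C7 as hydroxyl, and the samarium enolate should be protonated at C3a from the α face just vacated by that oxygen to give the trans-fused hydroxy ketone, which is also expected to be the more stable ring fusion (isopropyl trans to C4, 3β-OH hydrogen-bonded to the carbonyl).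

Step 11
Reactants: 16 3β,7α-dihydroxy-6α,8aβ-dimethyl-3α-(propan-2-yl)-3aα-H-2,3,3a,5,6,7,8,8a-octahydroazulen-4(1H)-one
Product: 18 3β-hydroxy-6,8aβ-dimethyl-3α-(propan-2-yl)-3aα-H-2,3,3a,8a-tetrahydroazulene-4,7(1H,8H)-dione, via 1,4-diketone 17 (not isolated)
Conditions: IBX (1.2 equiv), DMSO, rt; then IBX (2.5 equiv), 75 °C
Reagents that add atoms: none
Why: IBX should first oxidise the C7 alcohol and then dehydrogenate the 1,4-diketone through its enol to the endocyclic C5=C6 enedione, conjugated with both carbonyls, because the other α-carbons (C3a, C8) have only quaternary neighbours (C3, C8a), and the temporary C6 centre is removed.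

Step 12
Reactants: 18 3β-hydroxy-6,8aβ-dimethyl-3α-(propan-2-yl)-3aα-H-2,3,3a,8a-tetrahydroazulene-4,7(1H,8H)-dione
Product: 19 3β,4α-dihydroxy-6,8aβ-dimethyl-3α-(propan-2-yl)-3aα-H-2,3,3a,4,8,8a-hexahydroazulen-7(1H)-one
Conditions: Me4NBH(OAc)3 (5 equiv), MeCN/AcOH (1:1), −30 to −20 °C
Reagents that add atoms: none
Why: Evans–Saksena reduction, in which the 3β-hydroxyl should exchange onto boron and deliver hydride through a six-membered transition state to the β face of the C4 carbonyl to give the 4α-alcohol (anti to the 3β-OH), while the C7 carbonyl has no neighbouring hydroxyl and is not reduced by the triacetoxyborohydride.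

Step 13
Reactants: 19 3β,4α-dihydroxy-6,8aβ-dimethyl-3α-(propan-2-yl)-3aα-H-2,3,3a,4,8,8a-hexahydroazulen-7(1H)-one; 20 4-acetoxy-3-methoxybenzoic acid
Product: 22 3β-hydroxy-6,8aβ-dimethyl-7-oxo-3α-(propan-2-yl)-3aα-H-1,2,3,3a,4,7,8,8a-octahydroazulen-4α-yl 4-acetoxy-3-methoxybenzoate, via acid chloride 21 (not isolated)
Conditions: 20, (COCl)2, DMF (cat.), CH2Cl2, rt; then 19, pyridine, DMAP (10 mol%), CH2Cl2, 0 °C to rt
Reagents that add atoms: none
Why: Acylation of the secondary allylic C4 hydroxyl with the acid chloride made in situ should be selective because the tertiary C3 hydroxyl is too hindered to react, and no stereocentre is touched.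

Step 14
Reactants: 22 3β-hydroxy-6,8aβ-dimethyl-7-oxo-3α-(propan-2-yl)-3aα-H-1,2,3,3a,4,7,8,8a-octahydroazulen-4α-yl 4-acetoxy-3-methoxybenzoate
Product: 24 (3R,3aS,4S,7R,8aR)-3,7-dihydroxy-6,8a-dimethyl-3-(propan-2-yl)-1,2,3,3a,4,7,8,8a-octahydroazulen-4-yl 4-hydroxy-3-methoxybenzoate, via aryl acetate 23 (not isolated)
Conditions: NaBH4, CeCl3·7H2O, MeOH, −78 °C; then K2CO3 (0.5 equiv), MeOH, 0 °C
Reagents that add atoms: none
Why: Luche 1,2-reduction of the C7 enone carbonyl should occur from the α face, anti to the pseudo-axial C8a methyl (1,3 to C7), so that the hydroxyl emerges β, and the following carbonate methanolysis should cleave only the phenolic acetate and leave the hindered, electron-rich vanillate ester.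

**Compound list**

1 | prop-2-yn-1-ol | C#CCO | starting material
2 | isopropylmagnesium chloride | CC(C)[Mg]Cl | starting material
3 | 3-methyl-2-methylidenebutan-1-ol | C=C(CO)C(C)C | intermediate
4 | [(2R)-2-(propan-2-yl)oxiran-2-yl]methanol | OC[C@]1(C(C)C)CO1 | intermediate
5 | (2-methylprop-2-en-1-yl)magnesium chloride | C=C(C)C[Mg]Cl | starting material
6 | (2R)-5-methyl-2-(propan-2-yl)hex-5-ene-1,2-diol | C=C(C)CC[C@@](O)(C(C)C)CO | intermediate
7 | (2R)-2-hydroxy-5-methyl-2-(propan-2-yl)hex-5-enal | C=C(C)CC[C@@](O)(C(C)C)C=O | intermediate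
8 | furan | c1ccoc1 | starting material
9 | 2-lithiofuran (not isolated) | [Li]c1ccco1 | intermediate
10 | (1RS,2R)-1-(furan-2-yl)-5-methyl-2-(propan-2-yl)hex-5-ene-1,2-diol (carbinol epimers) | C=C(C)CC[C@@](O)(C(C)C)C(O)c1ccco1 | intermediate
11 | 6-hydroxy-2-[(3R)-3-hydroxy-2,6-dimethylhept-6-en-3-yl]-2H-pyran-3(6H)-one (mixture at the two ring centres) | C=C(C)CC[C@@](O)(C(C)C)C1OC(O)C=CC1=O | intermediate
12 | 6-[(3R)-3-hydroxy-2,6-dimethylhept-6-en-3-yl]-5-oxo-5,6-dihydro-2H-pyran-2-yl acetate (mixture at the two ring centres) | C=C(C)CC[C@@](O)(C(C)C)C1OC(OC(C)=O)C=CC1=O | intermediate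
13 | 2-[(3R)-3-hydroxy-2,6-dimethylhept-6-en-3-yl]pyrylium-3-olate (not isolated) | C=C(C)CC[C@@](O)(C(C)C)c1[o+]cccc1[O-] | intermediate
14 | 3aα,7α-epoxy-3β-hydroxy-8aβ-methyl-3α-(propan-2-yl)-2,3,3a,7,8,8a-hexahydroazulen-4(1H)-one | O=C2C=C[C@@H]4C[C@@]3(C)CC[C@@](O)(C(C)C)[C@]23O4 | intermediate
15 | 3aα,7α-epoxy-3β-hydroxy-6α,8aβ-dimethyl-3α-(propan-2-yl)-2,3,3a,5,6,7,8,8a-octahydroazulen-4(1H)-one | O=C2C[C@@H](C)[C@@H]4C[C@@]3(C)CC[C@@](O)(C(C)C)[C@]23O4 | intermediate
16 | 3β,7α-dihydroxy-6α,8aβ-dimethyl-3α-(propan-2-yl)-3aα-H-2,3,3a,5,6,7,8,8a-octahydroazulen-4(1H)-one (trans-fused) | O=C2C[C@@H](C)[C@@H](O)C[C@@]3(C)CC[C@@](O)(C(C)C)[C@H]23 | intermediate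
17 | 3β-hydroxy-6α,8aβ-dimethyl-3α-(propan-2-yl)-3aα-H-2,3,3a,5,6,8a-hexahydroazulene-4,7(1H,8H)-dione (not isolated) | O=C2C[C@@H](C)C(=O)C[C@@]3(C)CC[C@@](O)(C(C)C)[C@H]23 | intermediate
18 | 3β-hydroxy-6,8aβ-dimethyl-3α-(propan-2-yl)-3aα-H-2,3,3a,8a-tetrahydroazulene-4,7(1H,8H)-dione | O=C2C=C(C)C(=O)C[C@@]3(C)CC[C@@](O)(C(C)C)[C@H]23 | intermediate
19 | 3β,4α-dihydroxy-6,8aβ-dimethyl-3α-(propan-2-yl)-3aα-H-2,3,3a,4,8,8a-hexahydroazulen-7(1H)-one | O[C@H]2C=C(C)C(=O)C[C@@]3(C)CC[C@@](O)(C(C)C)[C@H]23 | intermediate
20 | 4-acetoxy-3-methoxybenzoic acid | COc1cc(C(=O)O)ccc1OC(C)=O | starting material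
21 | 4-acetoxy-3-methoxybenzoyl chloride (not isolated) | COc1cc(C(Cl)=O)ccc1OC(C)=O | intermediate
22 | 3β-hydroxy-6,8aβ-dimethyl-7-oxo-3α-(propan-2-yl)-3aα-H-1,2,3,3a,4,7,8,8a-octahydroazulen-4α-yl 4-acetoxy-3-methoxybenzoate | COc1cc(C(=O)O[C@H]2C=C(C)C(=O)C[C@@]3(C)CC[C@@](O)(C(C)C)[C@H]23)ccc1OC(C)=O | intermediate
23 | 3β,7β-dihydroxy-6,8aβ-dimethyl-3α-(propan-2-yl)-3aα-H-1,2,3,3a,4,7,8,8a-octahydroazulen-4α-yl 4-acetoxy-3-methoxybenzoate (not isolated) | COc1cc(C(=O)O[C@H]2C=C(C)[C@H](O)C[C@@]3(C)CC[C@@](O)(C(C)C)[C@H]23)ccc1OC(C)=O | intermediate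
24 | (3R,3aS,4S,7R,8aR)-3,7-dihydroxy-6,8a-dimethyl-3-(propan-2-yl)-1,2,3,3a,4,7,8,8a-octahydroazulen-4-yl 4-hydroxy-3-methoxybenzoate (CNP0189996.3) | COc1cc(C(=O)O[C@H]2C=C(C)[C@H](O)C[C@@]3(C)CC[C@@](O)(C(C)C)[C@H]23)ccc1O | target

**Step count and risks**

Total step count: 14. Longest linear sequence: 14 steps (1 to 24).

Step 8 (key step). What may go wrong: base-induced retro-aldol cleavage of the β-hydroxy ketone or capture of the pyrylium carbon by the free tertiary hydroxyl may compete with cycloaddition, and the facial bias may be eroded. The fallback masks the hydroxyl and relies on steric control. It sets out from 12: N-(trimethylsilyl)imidazole in CH2Cl2 at 0 °C should give the trimethylsilyl ether of acetoxypyranone 12 F1. Et3N in MeCN as in step 8 should then give the trimethylsilyl ether of tricyclic enone 14 F2, the silyloxy group rather than the isopropyl group taking the in-plane position beside the oxido oxygen. Citric acid in MeOH should remove the silyl group, and the route is rejoined at 14.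

Step 10. What may go wrong: the samarium enolate may be protonated at C3a from the β face, which gives the cis ring fusion. The fallback replaces kinetic protonation by thermodynamic equilibration at a more acidic stage. It sets out from 15: the cis-fused 3a-epimer of hydroxy ketone 16 F3 is oxidised with IBX as in step 11 to the cis-fused 3a-epimer of enedione 18 F4, in which C3a–H is α to the enedione carbonyl. Catalytic DBU in toluene should then equilibrate it through the C3a–C4 enol to the trans-fused isomer, and the route is rejoined at 18.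

Step 14. What may go wrong: hydride may add to the β face of the C7 carbonyl, which gives the 7α-alcohol. The fallback sets C7 by invertive substitution instead of facial control. It sets out from 22: NaBH4/CeCl3·7H2O in MeOH at −78 °C with a cold acetic acid quench should give the 7α-alcohol with the aryl acetate intact F5. A Mitsunobu reaction (4-nitrobenzoic acid, PPh3, DIAD, THF, 0 °C) should invert C7 to the 7β 4-nitrobenzoate F6. K2CO3 in MeOH at 0 °C should then cleave the activated nitrobenzoate and the aryl acetate while the vanillate ester stays, and the route is rejoined at 24.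

Further compounds
F1 | step 8 | trimethylsilyl ether of acetoxypyranone 12 | C=C(C)CC[C@@](O[Si](C)(C)C)(C(C)C)C1OC(OC(C)=O)C=CC1=O
F2 | step 8 | trimethylsilyl ether of tricyclic enone 14 | O=C2C=C[C@@H]4C[C@@]3(C)CC[C@@](O[Si](C)(C)C)(C(C)C)[C@]23O4
F3 | step 10 | cis-fused 3a-epimer of hydroxy ketone 16 (3aβ-H) | O=C2C[C@@H](C)[C@@H](O)C[C@@]3(C)CC[C@@](O)(C(C)C)[C@@H]23
F4 | step 10 | cis-fused 3a-epimer of enedione 18 (3aβ-H) | O=C2C=C(C)C(=O)C[C@@]3(C)CC[C@@](O)(C(C)C)[C@@H]23
F5 | step 14 | 7α-alcohol, the C7 epimer of 23 | COc1cc(C(=O)O[C@H]2C=C(C)[C@@H](O)C[C@@]3(C)CC[C@@](O)(C(C)C)[C@H]23)ccc1OC(C)=O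
F6 | step 14 | 7β 4-nitrobenzoate of 23 | COc1cc(C(=O)O[C@H]2C=C(C)[C@H](OC(=O)c4ccc(cc4)[N+](=O)[O-])C[C@@]3(C)CC[C@@](O)(C(C)C)[C@H]23)ccc1OC(C)=O
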